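**Plan**

1. The ring and its four stereocentres are (−)-quinic acid. The hard part is placing two kinds of acyl groups on the migration-prone O3/O4/O5 triol and ending with two enoates, four free phenols, a hemisuccinate and two free acids, which leaves almost no safe final deprotection.
2. The retrosynthesis therefore cuts the two Cα=Cβ bonds of the caffeoyl arms first, not their ester C–O bonds, giving 2 × 3,4-dihydroxybenzaldehyde and a bis(hydrogen malonate). It then cuts the O3/O5 malonyl C–O bonds, the O4 succinyl C–O bond and the C1 benzyl ester, back to quinic acid.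
3. Forward, no ring is formed. The succinyl unit is joined to O4 first (the only free secondary OH of the 3,5-bis-silyl ether), then the malonyl units to O3/O5 without base. All benzyl groups are removed by hydrogenolysis while the molecule has no alkene or arene of its own, and only then are both aryl-alkene arms completed in one two-directional Knoevenagel–Doebner condensation with the unprotected aldehyde.
4. Enabling feature: the esters on O3 and O5 of the cyclohexane ring C1–C6 are identical ArCH=CH–C(=O)O units, related by the local C2 axis through C1 and C4. In the precursor their Cα atoms are the only acidic CH2 groups, whereas the CH2CH2 of the O4 succinate is not acidic, so both C=C bonds can be made last, selectively, with nothing left to deprotect.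
5. Stereochemistry: C1, C3, C4 and C5 come unchanged from (−)-quinic acid, since no step breaks a ring C–O or C–C bond. The two E alkenes are set in the key step.

Key step: step 7

Assumption: the SMILES is read as 3,5-di-O-(E)-caffeoyl-4-O-succinoyl-(−)-quinic acid, with O1–H, O3 and O4 on one ring face, O5 and the C1 carboxyl on the other, and C3 and C5 both R.

**Route**

Step 1
Reactants: 1 (−)-quinic acid; 2 benzyl bromide
Product: 3 benzyl quinate (benzyl ester of (−)-quinic acid, all four hydroxyls free)
Conditions: Cs2CO3 (0.5 equiv), MeOH/H2O, evaporate; then BnBr (1.1 equiv), DMF, rt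
Reagents that add atoms: benzyl bromide, BrCc1ccccc1
Why: O-Alkylation of the cesium carboxylate (SN2 esterification) is selective for the acid over the four hydroxyls, which carbonate does not deprotonate, and touches no stereocentre.

Step 2
Reactants: 3 benzyl quinate; 4 tert-butyldimethylsilyl chloride
Product: 5 benzyl 3,5-bis-O-(tert-butyldimethylsilyl)quinate (O1–H and O4–H free)
Conditions: TBSCl (2.2 equiv), Et3N (3 equiv), DMF, 0 °C → rt
Reagents that add atoms: tert-butyldimethylsilyl chloride, CC(C)(C)[Si](C)(C)Cl
Why: Sterically controlled silyl ether formation: as with methyl quinate, the axial O3–H and equatorial O5–H should be silylated while the O4–H flanked by both and the tertiary O1–H stay free, so O4 is singled out without a separate protecting step.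

Step 3
Reactants: 5 benzyl 3,5-bis-O-(tert-butyldimethylsilyl)quinate; 6 mono-benzyl succinate (4-(benzyloxy)-4-oxobutanoic acid)
Product: 8 benzyl 3,5-bis-O-(tert-butyldimethylsilyl)-4-O-[4-(benzyloxy)-4-oxobutanoyl]quinate, via benzyl 4-chloro-4-oxobutanoate 7 (not isolated)
Conditions: 6, (COCl)2, cat. DMF, CH2Cl2, 0 °C → rt, evaporate; then 5, pyridine, DMAP (0.3 equiv), CH2Cl2, 0 → 35 °C
Reagents that add atoms: mono-benzyl succinate, OC(=O)CCC(=O)OCc1ccccc1
Why: Acid chloride formation followed by DMAP-catalysed esterification puts the succinyl unit on O4, the only remaining secondary hydroxyl, because the tertiary α-hydroxy ester O1–H is too hindered and electron-poor to compete.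

Step 4
Reactants: 8 benzyl 3,5-bis-O-(tert-butyldimethylsilyl)-4-O-[4-(benzyloxy)-4-oxobutanoyl]quinate
Product: 9 benzyl 4-O-[4-(benzyloxy)-4-oxobutanoyl]quinate (O1–H, O3–H and O5–H free)
Conditions: HF·pyridine, pyridine, THF, 0 °C → rt
Reagents that add atoms: none
Why: Fluoride cleavage of the two secondary TBS ethers under buffered acidic conditions generates no alkoxide, so the O4 ester should stay in place and the benzyl esters are inert.

Step 5
Reactants: 9 benzyl 4-O-[4-(benzyloxy)-4-oxobutanoyl]quinate; 10 Meldrum's acid (2,2-dimethyl-1,3-dioxane-4,6-dione)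
Product: 11 benzyl 3,5-bis-O-(carboxyacetyl)-4-O-[4-(benzyloxy)-4-oxobutanoyl]quinate (bis(hydrogen malonate))
Conditions: Meldrum's acid (2.3 equiv), toluene, 90 °C
Reagents that add atoms: Meldrum's acid, CC1(C)OC(=O)CC(=O)O1
Why: Thermal alcoholysis of Meldrum's acid (ring opening with loss of acetone) gives malonic half esters without any base, so acyl migration is not promoted, and the two secondary hydroxyls should react well before the hindered tertiary O1–H.

Step 6
Reactants: 11 benzyl 3,5-bis-O-(carboxyacetyl)-4-O-[4-(benzyloxy)-4-oxobutanoyl]quinate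
Product: 12 3,5-bis-O-(carboxyacetyl)-4-O-(3-carboxypropanoyl)quinic acid (tetra-acid)
Conditions: H2 (1 atm), 10% Pd/C, THF, rt
Reagents that add atoms: none
Why: Catalytic hydrogenolysis cleaves both benzyl esters cleanly because at this stage the molecule has no alkene, catechol or other reducible group, which is the reason the aryl-alkene arms are built only afterwards.

Step 7
Reactants: 12 3,5-bis-O-(carboxyacetyl)-4-O-(3-carboxypropanoyl)quinic acid; 13 3,4-dihydroxybenzaldehyde
Product: 15 3,5-di-O-[(E)-caffeoyl]-4-O-succinoyl-(−)-quinic acid (target), via bis-arylidenemalonate tetra-acid 14 (not isolated)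
Conditions: 13 (3 equiv), pyridine, piperidine (0.3 equiv), 50 °C, Ar; then cold 1 M HCl, C18 chromatography
Reagents that add atoms: 3,4-dihydroxybenzaldehyde, O=Cc1ccc(O)c(O)c1
Why: Piperidine turns 13 into an iminium ion that is attacked by the enol of each malonic half-ester CH2 (Knoevenagel), loss of piperidine gives the arylidenemalonic half esters 14, and pyridine-mediated decarboxylation then gives the enoates (Doebner modification). The closest known reaction is the preparation of caffeate and ferulate esters of alcohols, quinic acid derivatives included, from their hydrogen malonates and unprotected hydroxybenzaldehydes. No ring is closed and no sp3 stereocentre is formed or touched. The two new C=C bonds are the only new stereo elements and should come out E, because protonation after loss of CO2 gives the conjugated enoate with aryl and ester trans, the thermodynamically preferred geometry. The step needs site selectivity for the O3 and O5 arms over the O4 arm, secured because only the malonyl CH2 groups are acidic while the succinyl CH2CH2 is not, and it needs the acyl pattern to hold, secured because O3, O4 and O5 are all acylated and the tertiary O1–H is the only free ring hydroxyl. Phenols, carboxylic acids and the hemisuccinate are spectators, so the product of this step is the target itself.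

**Compound list**

1 | (−)-quinic acid | O[C@H]1[C@H](O)C[C@](O)(C(=O)O)C[C@H]1O | starting material
2 | benzyl bromide | BrCc1ccccc1 | starting material
3 | benzyl quinate | O[C@H]1[C@H](O)C[C@](O)(C(=O)OCc2ccccc2)C[C@H]1O | intermediate
4 | tert-butyldimethylsilyl chloride | CC(C)(C)[Si](C)(C)Cl | starting material
5 | benzyl 3,5-bis-O-(tert-butyldimethylsilyl)quinate | O[C@H]1[C@H](O[Si](C)(C)C(C)(C)C)C[C@](O)(C(=O)OCc2ccccc2)C[C@H]1O[Si](C)(C)C(C)(C)C | intermediate
6 | mono-benzyl succinate (4-(benzyloxy)-4-oxobutanoic acid) | OC(=O)CCC(=O)OCc1ccccc1 | starting material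
7 | benzyl 4-chloro-4-oxobutanoate | ClC(=O)CCC(=O)OCc1ccccc1 | intermediate
8 | benzyl 3,5-bis-O-(tert-butyldimethylsilyl)-4-O-[4-(benzyloxy)-4-oxobutanoyl]quinate | O=C(OCc1ccccc1)CCC(=O)O[C@H]1[C@H](O[Si](C)(C)C(C)(C)C)C[C@](O)(C(=O)OCc2ccccc2)C[C@H]1O[Si](C)(C)C(C)(C)C | intermediate
9 | benzyl 4-O-[4-(benzyloxy)-4-oxobutanoyl]quinate | O=C(OCc1ccccc1)CCC(=O)O[C@H]1[C@H](O)C[C@](O)(C(=O)OCc2ccccc2)C[C@H]1O | intermediate
10 | Meldrum's acid | CC1(C)OC(=O)CC(=O)O1 | starting material
11 | benzyl 3,5-bis-O-(carboxyacetyl)-4-O-[4-(benzyloxy)-4-oxobutanoyl]quinate | O=C(OCc1ccccc1)CCC(=O)O[C@H]1[C@H](OC(=O)CC(=O)O)C[C@](O)(C(=O)OCc2ccccc2)C[C@H]1OC(=O)CC(=O)O | intermediate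
12 | 3,5-bis-O-(carboxyacetyl)-4-O-(3-carboxypropanoyl)quinic acid | O=C(O)CCC(=O)O[C@H]1[C@H](OC(=O)CC(=O)O)C[C@](O)(C(=O)O)C[C@H]1OC(=O)CC(=O)O | intermediate
13 | 3,4-dihydroxybenzaldehyde | O=Cc1ccc(O)c(O)c1 | starting material
14 | 3,5-bis-O-[2-carboxy-3-(3,4-dihydroxyphenyl)prop-2-enoyl]-4-O-(3-carboxypropanoyl)quinic acid (geometry of the arylidenemalonate C=C not defined; both isomers converge) | O=C(O)CCC(=O)O[C@H]1[C@H](OC(=O)C(C(=O)O)=Cc2ccc(O)c(O)c2)C[C@](O)(C(=O)O)C[C@H]1OC(=O)C(C(=O)O)=Cc1ccc(O)c(O)c1 | intermediate
15 | 3,5-di-O-[(E)-caffeoyl]-4-O-succinoyl-(−)-quinic acid (CNP0133919.1) | O=C(O)CCC(=O)O[C@H]1[C@H](OC(=O)/C=C/c2ccc(O)c(O)c2)C[C@](O)(C(=O)O)C[C@H]1OC(=O)/C=C/c1ccc(O)c(O)c1 | target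

**Step count and risks**

Total steps: 7. Longest linear sequence: 7 steps (1 → 15).

Step 7 (key step). What may go wrong: the malonic half esters may lose CO2 before they condense and leave acetates, only one arm may condense, or the aldehyde and the product catechols may oxidise under the amine base. The fallback replaces C=C formation by ester C–O formation with preformed, benzyl-protected caffeoyl units, and sets out from diol 9. Commercial 3,4-bis(benzyloxy)benzaldehyde is condensed with malonic acid (pyridine, piperidine, 90 °C) to (E)-3,4-bis(benzyloxy)cinnamic acid F1. This is converted with (COCl)2 and cat. DMF into (E)-3,4-bis(benzyloxy)cinnamoyl chloride F2. F2 acylates O3 and O5 of 9 (pyridine, DMAP, CH2Cl2, 0 °C → rt) to give benzyl 3,5-bis-O-[(E)-3,4-bis(benzyloxy)cinnamoyl]-4-O-[4-(benzyloxy)-4-oxobutanoyl]quinate F3. All six benzyl groups (four aryl ethers, two esters) are then removed without reduction by BCl3 and pentamethylbenzene in CH2Cl2 (−78 → 0 °C), which should spare the enoates. The fallback comes back to the route at target 15.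

Step 5. What may go wrong: the thermal malonylation has only steric site control, so the tertiary O1–H may also be acylated, the axial O3–H may react incompletely, and at 90 °C the O4 ester may migrate or the half esters may decarboxylate. The fallback sets out from diol 9 and uses a low-temperature carbodiimide esterification with commercial mono-benzyl malonate (EDC·HCl, cat. DMAP, CH2Cl2, 0 °C → rt). This should give benzyl 3,5-bis-O-[3-(benzyloxy)-3-oxopropanoyl]-4-O-[4-(benzyloxy)-4-oxobutanoyl]quinate F4. Hydrogenolysis of its four benzyl esters (H2, Pd/C, THF) gives the tetra-acid directly, so the fallback comes back to the route at 12.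

Step 3. What may go wrong: acylation of the O4–H between two silyl ethers may be slow, and forcing it may cause silyl migration or acylation of O1. The fallback drops the silyl detour and sets out from tetrol 3. Acid chloride 7, prepared as in step 3, is used with 2-aminoethyl diphenylborinate (10 mol %) and iPr2NEt in MeCN (0 °C → rt). The catalyst binds the cis-3,4-diol as a borinate and directs acylation to its equatorial oxygen, O4. This should give diol 9 directly, where the fallback comes back to the route; it makes no compound outside the compound list (F0).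

**Further compounds**

F1 | step 7 | (E)-3,4-bis(benzyloxy)cinnamic acid | OC(=O)/C=C/c1ccc(OCc2ccccc2)c(OCc2ccccc2)c1
F2 | step 7 | (E)-3,4-bis(benzyloxy)cinnamoyl chloride | O=C(Cl)/C=C/c1ccc(OCc2ccccc2)c(OCc2ccccc2)c1
F3 | step 7 | benzyl 3,5-bis-O-[(E)-3,4-bis(benzyloxy)cinnamoyl]-4-O-[4-(benzyloxy)-4-oxobutanoyl]quinate | O=C(OCc1ccccc1)CCC(=O)O[C@H]1[C@H](OC(=O)/C=C/c2ccc(OCc3ccccc3)c(OCc3ccccc3)c2)C[C@](O)(C(=O)OCc2ccccc2)C[C@H]1OC(=O)/C=C/c1ccc(OCc2ccccc2)c(OCc2ccccc2)c1
F4 | step 5 | benzyl 3,5-bis-O-[3-(benzyloxy)-3-oxopropanoyl]-4-O-[4-(benzyloxy)-4-oxobutanoyl]quinate | O=C(OCc1ccccc1)CCC(=O)O[C@H]1[C@H](OC(=O)CC(=O)OCc2ccccc2)C[C@](O)(C(=O)OCc2ccccc2)C[C@H]1OC(=O)CC(=O)OCc1ccccc1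
F0 | step 3 | none | none
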